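**No plateau yet.** A plateau cannot be read off the autumn flask: up to 10.0 min its target readings lie near a straight line.

all flasks: partner 0.0728 M

| run | substrate | remark | time |
|---|---|---|---|
| autumn | 0.091 M | the very flask that is asked about, followed so far |  |
| winter | 0.14 M | run made earlier |  |
| flask | 0.091 M |  | 20 min |

| autumn: time / min | autumn: target / % | winter: time / min | winter: target / % |
|---|---|---|---|
| 2.50 | 3.2 | 5.00 | 6.0 |
| 5.00 | 6.3 | 10.0 | 11.5 |
| 8.00 | 10.0 | 15.0 | 12.8 |
| 10.0 | 11.3 | 20.0 | 14.6 |

(scatter of a reading: 0.5 percentage points)

* amount of target in percent of the substrate charged, at 2.0 min, 6.0 min, 12 min and 20 min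



**Charge time.** Let τ be the charge time, the time in which the early pace of target would account for the whole substrate charge. The autumn readings at 5.00 min and 8.00 min give 79.8 min. The line t/τ then gives 2.51% at 2.0 min and 7.52% at 6.0 min.

**First objection.** τ might depend on the charge. The winter run, with 1.54 times the substrate, gives 87.0 min at 10.0 min, close to the autumn value given the scatter. Up to that time the two runs therefore agree in percent within the scatter, and τ is carried from one charge to the other.

**Second objection.** The line is in doubt late on: it gives 25.1% at 20 min, but the winter run read 14.6%. The later points are better taken from the winter curve: 12.0% at 12 min by interpolation, and 14.6% at 20 min.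

**Third objection.** Partner might have bent the winter curve. Taking one partner per target, the last winter reading is 0.0204 M, less than the 0.0728 M charged, so the target read accounts for part of the partner, and any other use of partner is not read in the runs.

**The forecast.** It gives 2.6%, 7.5%, 12.4% and 15.3%, holding that “the autumn flask should track the winter curve”. At 20 min it stands 0.7 percentage points above the reckoning here.

**The flask.** The autumn flask gives 2.13%, 7.90%, 13.0% and 16.9%, so the forecast holds. At 20 min it stands at 67.4% of the line t/τ, and the winter run at 58.2%.

    substrate ⇌ open intermediate (K = 0.460, k = 0.00475 /s)
    partner → second intermediate (k = 0.00961 /s)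
    open intermediate + second intermediate → target (k = 0.0496 /M/s)
    target ⇌ isomer of the product (K = 2.00, k = 0.0168 /s)

In the autumn flask, partner, the limiting reagent, turned into second intermediate with a half-life of 1.2 min by that path, falling to 31.6% of its charge at 2.00 min and 0.313% at 10.0 min. Meanwhile second intermediate, at 0.0468 M at 2.00 min and 0.0443 M at 10.0 min, met open intermediate to give target, which exchanged with isomer of the product, and at 20.0 min the flask held 16.9% target and 32.2% isomer of the product.

Readings and results come from a simulation from invented constants, noise included.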